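The readings stem from a simulated flask with constants of no real substance.

Late in a run, what is left at the last reading is the thing I carry over, and each new flask is read at that same late moment.

| flask | electrophile | nucleophile | protic impurity | remark | time |
|---|---|---|---|---|---|
| autumn | 5 mM | 14 mM | 1 mM | run made earlier |  |
| noon | 5 mM | 23 mM | 1 mM | run made earlier |  |
| birch | 5.0 mM | 10.0 mM | 1.00 mM |  | 3.0 min |
| elm | 5.0 mM | 13.0 mM | 1.00 mM |  | 3.0 min |
| maple | 5.0 mM | 17.0 mM | 1.00 mM |  | 3.0 min |

| run | time / min | electrophile / % | target / % |
|---|---|---|---|
| autumn | 0.667 | 48.6 | 15.1 |
| autumn | 1.33 | 31.8 | 11.6 |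
| autumn | 2.00 | 24.2 | 8.5 |
| autumn | 2.50 | 20.4 | 8.0 |
| autumn | 3.00 | 16.4 | 8.7 |
| noon | 0.667 | 32.9 | 12.1 |
| noon | 1.33 | 17.7 | 5.5 |
| noon | 2.00 | 8.5 | 3.1 |
| noon | 2.50 | 6.2 | 3.2 |
| noon | 3.00 | 4.9 | 4.5 |

(standard deviation of a reading: 1 percentage point)

- part of the electrophile that has reacted at the end, birch
- part of the electrophile that has reacted at the end, elm
- part of the electrophile that has reacted at the end, maple
- what raising the concentration of nucleophile from its lowest to its highest value here does to the part of the electrophile that has reacted (changes below 5 percentage points count as none) (it falls / it rises / no change)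

- the numbers in the tables scatter with a standard deviation of 1 percentage point
- on the list of suspects stand: electrophile + nucleophile <-> acid set free + target; nucleophile + acid set free <-> protonated nucleophile; nucleophile + target -> over-reaction product; electrophile + protic impurity -> quenched substrate

*What do you take from the last row of each run?* The fraction of electrophile left at 3.00 min: 16.4% in autumn, 4.9% in noon. Written as half-lives gone by, those are 2.61 and 4.35.

*And then?* I divide each by the equivalents of nucleophile, its charge over the electrophile's charge, which gives 0.932 and 0.946. These two are close, so I keep their mean: the half-lives counted per equivalent of nucleophile at this reading time, 0.939.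

*The decay slows as it goes, so what does a half-life mean here?* It is no rate constant. It is the fraction left at one time, rewritten so that in these two runs it grows in step with the nucleophile, with the time, the electrophile and the protic impurity held.

*Where is it weakest?* The nucleophile charges of birch and elm lie below those of both runs, so there I am extrapolating. Both runs also charge the same electrophile, so dividing by that charge is my assumption.

*Your numbers?* The part reacted is one minus a half raised to the count times the equivalents: 72.8% for birch, 81.6% for elm and 89.1% for maple. That is a rise of 16 percentage points, more than the 5 points that counts as a change.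

The forecast gives 72%, 81% and 89%, and on the trend, it rises: “Conversion rises with nucleophile.” Mine stands slightly higher at birch and elm.

The flasks give 71.9%, 80.8% and 89.1%, and the trend is that it rises, by 17 points.

    electrophile + nucleophile ⇌ acid set free + target (K = 3.20, k = 1.08 M⁻¹ s⁻¹)
    nucleophile + acid set free ⇌ protonated nucleophile, settled at all times (K = 7.61 × 10⁵ M⁻¹)
    nucleophile + target → over-reaction product (k = 3.69 M⁻¹ s⁻¹)
    electrophile + protic impurity → quenched substrate (k = 18.5 M⁻¹ s⁻¹)

Birch's own count comes to 0.915 per equivalent, against the 0.939 carried. In birch, the forward main step uses electrophile at 0.58 times the rate of quenching just after the start, 5.6 times at 0.670 min and 310 times at 3.00 min. By then the protic impurity is down to 0.0524% of its charge and quenched substrate stands at 20.0%. A neighbour of birch charged with 12 mM of electrophile has 0.833 equiv of nucleophile, so the count gives 58.1% of its electrophile left, and that flask still holds 58.9% of the electrophile charged.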